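**Retrosynthetic overview**
1. Target (methylene-bridged dimer) ⇒ two molecules of the monomeric enolised β-diketone plus formaldehyde (Knoevenagel/Michael at C2).
2. Monomer ⇒ O-demethylation, benzylic oxidation (C1 carbonyl) and ring acetylation (C7) of 5,7-dimethoxy-1,1-dimethyl-2-tetralone.
3. Key disconnection: six-membered ring B with its gem-dimethyl carbon ⇒ one-carbon ring expansion of 4,6-dimethoxyindan-1-one by Me2C insertion from 2-diazopropane (1,2-aryl shift).
4. Indanone ⇒ Fries-type lactone-to-ketone rearrangement of 7-hydroxychroman-2-one, made from resorcinol and acrylic acid.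
5. Ring order: benzene ring bought (resorcinol) → lactone ring → five-membered carbocycle → ring B by expansion → dimerisation last.

Assumption: the target has no stereocentre or other stereogenic element, so there is no enantiomer to choose; the route gives the one achiral compound.

**Step 1**
Reactants: 1 resorcinol; 2 acrylic acid
Product: 4 7-hydroxychroman-2-one, via 3-(2,4-dihydroxyphenyl)propanoic acid 3 (not isolated)
Conditions: 4-MeC6H4SO3H·H2O (10 mol%), toluene, reflux, Dean–Stark
Reagents that add atoms: none
Why: Acid-catalysed Friedel–Crafts hydroarylation of acrylic acid at C4 of resorcinol (ortho to one hydroxyl, para to the other), then lactonisation of the ortho-hydroxy acid, a known way to 3,4-dihydrocoumarins; no stereocentre.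

**Step 2**
Reactants: 4 7-hydroxychroman-2-one
Product: 5 4,6-dihydroxyindan-1-one
Conditions: AlCl3 (5 equiv), NaCl, melt, 180–190 °C, 1 h; then ice/aq. HCl
Reagents that add atoms: none
Why: Fries-type lactone-to-indanone rearrangement (the classical AlCl3-melt conversion of dihydrocoumarin into 4-hydroxyindan-1-one): the tethered acylium can only close on the one free carbon ortho to the side chain, which is the position meta to both oxygens that ordinary substitution of resorcinol cannot reach.

**Step 3**
Reactants: 5 4,6-dihydroxyindan-1-one
Product: 6 4,6-dimethoxyindan-1-one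
Conditions: MeI (3 equiv), K2CO3 (3 equiv), acetone, reflux
Reagents that add atoms: iodomethane, CI
Why: Williamson O-methylation of the two free, non-chelated phenols protects them from the diazoalkane and the later oxidation, and K2CO3 does not alkylate the ketone.

**Step 4**
Reactants: 6 4,6-dimethoxyindan-1-one; 7 acetone hydrazone
Product: 9 5,7-dimethoxy-1,1-dimethyl-3,4-dihydronaphthalen-2(1H)-one, via 2-diazopropane 8 (not isolated)
Conditions: 7 (3 equiv), Ag2O, KOH (cat.), Et2O, −20 °C, cold filtration; the red solution added to 6, Sc(OTf)3 (10 mol%), CH2Cl2, −78 to −30 °C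
Reagents that add atoms: none
Why: Proposed new method: Sc(OTf)3-catalysed insertion of a non-stabilised dialkyl diazoalkane into the aryl–carbonyl bond of a 1-indanone, in which the scandium-bound ketone (meta to both methoxy groups, so not deactivated) is attacked by the diazo carbon to give a β-oxido tertiary diazonium ion and the aryl group, a better migrating group than the ring CH2, undergoes the 1,2-shift with loss of N2, enlarging the five-membered ring to ring B and creating the gem-dimethyl quaternary carbon in one event while the hindered α-quaternary product resists a second homologation; the closest known reaction type is the Lewis-acid-catalysed Büchner–Curtius–Schlotterbeck/Tiffeneau–Demjanov-type homologation of cycloalkanones with substituted diazomethanes and the aryl-shift expansion of 1-indanones to 2-tetralones with (trimethylsilyl)diazomethane; no stereocentre is formed.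

**Step 5**
Reactants: 9 5,7-dimethoxy-1,1-dimethyl-3,4-dihydronaphthalen-2(1H)-one; 10 acetyl chloride
Product: 11 6-acetyl-5,7-dimethoxy-1,1-dimethyl-3,4-dihydronaphthalen-2(1H)-one
Conditions: AlCl3 (1.3 equiv), CH2Cl2, −10 to 0 °C
Reagents that add atoms: none
Why: Friedel–Crafts acylation goes to C6 between the two methoxy groups because the only other free ring carbon (C8) is blocked by the peri gem-dimethyl group, and at this stage there is no β-diketone to compete for the acylium ion.

**Step 6**
Reactants: 11 6-acetyl-5,7-dimethoxy-1,1-dimethyl-3,4-dihydronaphthalen-2(1H)-one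
Product: 12 7-acetyl-3-hydroxy-6,8-dimethoxy-4,4-dimethylnaphthalen-1(4H)-one (enol form of the 1,3-dione)
Conditions: O2 (1 atm), N-hydroxyphthalimide (20 mol%), Co(OAc)2 (2 mol%), MeCN, 70 °C
Reagents that add atoms: dioxygen, O=O
Why: N-hydroxyphthalimide/cobalt-catalysed aerobic benzylic oxidation: the phthalimide-N-oxyl radical abstracts the weakest C–H (the benzylic CH2 ortho to a methoxy group) and the hydroperoxide collapses to the aryl ketone, completing the β-diketone.

**Step 7**
Reactants: 12 7-acetyl-3-hydroxy-6,8-dimethoxy-4,4-dimethylnaphthalen-1(4H)-one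
Product: 13 7-acetyl-3,6,8-trihydroxy-4,4-dimethylnaphthalen-1(4H)-one
Conditions: BBr3 (5 equiv), CH2Cl2, −78 °C to rt; then H2O
Reagents that add atoms: none
Why: Lewis-acid ether cleavage (BBr3 demethylation) is easy here because both methoxy groups sit ortho to carbonyl groups and are cleaved through chelated aryloxyboranes that hydrolyse on work-up.

**Step 8**
Reactants: 13 7-acetyl-3,6,8-trihydroxy-4,4-dimethylnaphthalen-1(4H)-one (2 equiv); 14 formaldehyde
Product: 16 2,2'-methylenebis[7-acetyl-3,6,8-trihydroxy-4,4-dimethylnaphthalen-1(4H)-one] (target), via 2-methylidene trione 15 (not isolated)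
Conditions: 37% aq. HCHO (0.5 equiv), Et3N (cat.), MeOH, rt; then dil. HCl
Reagents that add atoms: none
Why: Knoevenagel condensation of formaldehyde at C2 of the cyclic β-diketone, then Michael addition of a second enol to the 2-methylidene trione, the standard assembly of methylene-bridged bis(β-diketones); no stereocentre arises.

**Compound list**
1 | resorcinol | Oc1cccc(O)c1 | starting material
2 | acrylic acid | C=CC(=O)O | starting material
3 | 3-(2,4-dihydroxyphenyl)propanoic acid | OC(=O)CCc1ccc(O)cc1O | intermediate
4 | 7-hydroxychroman-2-one (7-hydroxy-3,4-dihydro-2H-chromen-2-one) | O=C1CCc2ccc(O)cc2O1 | intermediate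
5 | 4,6-dihydroxyindan-1-one | O=C1CCc2c(O)cc(O)cc21 | intermediate
6 | 4,6-dimethoxyindan-1-one | COc1cc(OC)c2CCC(=O)c2c1 | intermediate
7 | acetone hydrazone | CC(C)=NN | starting material
8 | 2-diazopropane | CC(C)=[N+]=[N-] | intermediate
9 | 5,7-dimethoxy-1,1-dimethyl-3,4-dihydronaphthalen-2(1H)-one | COc1cc(OC)c2CCC(=O)C(C)(C)c2c1 | intermediate
10 | acetyl chloride | CC(=O)Cl | starting material
11 | 6-acetyl-5,7-dimethoxy-1,1-dimethyl-3,4-dihydronaphthalen-2(1H)-one | CC(=O)c1c(OC)cc2c(c1OC)CCC(=O)C2(C)C | intermediate
12 | 7-acetyl-3-hydroxy-6,8-dimethoxy-4,4-dimethylnaphthalen-1(4H)-one | CC(=O)c1c(OC)cc2c(c1OC)C(=O)C=C(O)C2(C)C | intermediate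
13 | 7-acetyl-3,6,8-trihydroxy-4,4-dimethylnaphthalen-1(4H)-one | CC(=O)c1c(O)cc2c(c1O)C(=O)C=C(O)C2(C)C | intermediate
14 | formaldehyde | C=O | starting material
15 | 7-acetyl-6,8-dihydroxy-4,4-dimethyl-2-methylidenenaphthalene-1,3(2H,4H)-dione (2-methylidene trione) | CC(=O)c1c(O)cc2c(c1O)C(=O)C(=C)C(=O)C2(C)C | intermediate
16 | 2,2'-methylenebis[7-acetyl-3,6,8-trihydroxy-4,4-dimethylnaphthalen-1(4H)-one] | CC(=O)c1c(O)cc2c(c1O)C(=O)C(CC1=C(O)C(C)(C)c3cc(O)c(C(C)=O)c(O)c3C1=O)=C(O)C2(C)C | target

**Step count**
Total steps: 8. Longest linear sequence: 8 (fully linear; 2-diazopropane is made and consumed inside step 4).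

**Steps most likely to fail**

Step 2 (melt rearrangement). The extra phenol may slow the acylation or favour intermolecular acylation and charring. Fallback, setting out from 4 and returning at 6: open and O-methylate the lactone with Me2SO4 in aqueous NaOH and acidify to give 3-(2,4-dimethoxyphenyl)propanoic acid F1. Then close the five-membered ring by intramolecular Friedel–Crafts acylation in P2O5/MeSO3H or polyphosphoric acid at 60–80 °C. This gives 6 directly and passes over 5.

Step 4 (the proposed new ring expansion). 2-Diazopropane may decompose on the Lewis acid, add sluggishly to the aryl ketone, or give some CH2 migration. Fallback by known chemistry, setting out from 6 and returning at 9: ring-expand 6 with (trimethylsilyl)diazomethane and BF3·OEt2 in CH2Cl2 at −78 °C (aryl shift). This gives racemic 5,7-dimethoxy-1-(trimethylsilyl)-3,4-dihydronaphthalen-2(1H)-one F2, which is protodesilylated on aqueous acid work-up to 5,7-dimethoxy-3,4-dihydronaphthalen-2(1H)-one F3. Double C-methylation of the benzylic α-carbon with NaH (2.2 equiv) and MeI in THF then gives 9.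

Step 6 (benzylic oxidation). Over-oxidation at the new active methylene or sluggish hydrogen abstraction are possible. Fallback, setting out from 11 and returning at 12: dehydrogenate the ring with 2,3-dichloro-5,6-dicyano-1,4-benzoquinone in refluxing dioxane to the conjugated enone 6-acetyl-5,7-dimethoxy-1,1-dimethylnaphthalen-2(1H)-one F4. Then oxidise the enone to the β-diketone with t-BuOOH and Na2PdCl4 (cat.) in aqueous AcOH at 50 °C (Wacker–Tsuji-type oxidation, oxygen placed on the β-carbon), which gives 12.

**Further compounds**
F1 | step 2 | 3-(2,4-dimethoxyphenyl)propanoic acid | COc1ccc(CCC(=O)O)c(OC)c1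
F2 | step 4 | 5,7-dimethoxy-1-(trimethylsilyl)-3,4-dihydronaphthalen-2(1H)-one (racemic) | COc1cc(OC)c2CCC(=O)C([Si](C)(C)C)c2c1
F3 | step 4 | 5,7-dimethoxy-3,4-dihydronaphthalen-2(1H)-one | COc1cc(OC)c2CCC(=O)Cc2c1
F4 | step 6 | 6-acetyl-5,7-dimethoxy-1,1-dimethylnaphthalen-2(1H)-one | CC(=O)c1c(OC)cc2c(c1OC)C=CC(=O)C2(C)C
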